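- 3 questions on 4 flasks are asked, and we answer them with one reckoning of ours: we follow the fraction of D left, not the fraction of E made, and we follow it through its rate.

| flask | D | Q | remark | time |
|---|---|---|---|---|
| oak | 0.82 M | 22 mM | run made earlier |  |
| maple | 0.82 M | 240 mM | run made earlier |  |
| elm | 1.2 M | 75 mM | run made earlier |  |
| midnight | 0.82 M | 75 mM |  | 4.0 h |
| winter | 1.5 M | 300 mM |  | 4.0 h |
| spring | 2.5 M | 25 mM |  | 4.0 h |
| dusk | 0.60 M | 300 mM |  | 4.0 h |

- oak (time / h: E / %, D / %): 0.200: 0.6, 92.9; 0.667: 2.1, 80.0; 1.00: 2.1, 71.6; 1.50: 5.0, 60.5; 2.50: 10.6, 41.8; 3.00: 12.9, 34.0; 4.00: 16.9, 20.2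
- maple (time / h: E / %, D / %): 0.200: 1.7, 93.3; 0.667: 4.8, 79.4; 1.00: 8.9, 70.9; 1.50: 12.9, 57.6; 2.50: 19.7, 36.7; 3.00: 22.0, 28.1; 4.00: 26.5, 12.5
- elm (time / h: E / %, D / %): 0.333: 1.5, 92.4; 1.00: 4.0, 80.7; 2.00: 8.8, 65.3; 3.00: 13.1, 51.8; 4.00: 17.3, 42.1

(each reading ± 0.5 percentage points)

- at the start none of D is in solution
- what has only dissolved of D counts as not reacted
- a reading or a percentage of E counts all its forms, free or not

- the flasks put in order of amount of E, in percent of the D charged, best first, at 4.0 h (midnight / winter / spring / dusk)
- the amount of E, in percent of the D charged of the flask you put first, at 4.0 h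
- the amount of E, in percent of the D charged of the flask you put last, at 4.0 h

- Elm starts by losing 0.228 h⁻¹ of its charge, and oak's 0.355 h⁻¹, told as a share of elm's larger charge, becomes 0.243 h⁻¹, so these two runs, which differ in Q as well as in charge, start at nearly the same absolute rate.
- Time slows it: elm's last hour runs at 0.0970 h⁻¹, a factor 2.35 below the start, while ten times the Q, from oak to maple, raises the amount lost by a factor of 1.10.
- Over the whole run, elm's start rate held for 4.0 h comes to 91.2 % of its charge, but with the slowing elm loses a fraction 0.634 of that, which is the common loss, the amount of D gone by that time at a given Q, 0.695 M.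
- The fraction left is one minus common loss over charge, which gives 15.3 % for midnight, 53.7 % for winter and 72.2 % for spring, while dusk charges less than the common loss, so we reckon the reading of D in dusk at zero.
- Taking E per D lost from the run nearest in Q, 0.303 from maple, 0.299 from elm and 0.212 from oak, we reckon dusk 30.3 %, midnight 25.3 %, winter 14.0 % and spring 5.89 %.
- The forecast, holding that “The D loss curves coincide in absolute terms”, gives the same order, dusk > midnight > winter > spring, but its 28.5 % stands below our first and its 6.2 % above our last.
- The flask gives dusk > midnight > winter > spring, with 31.7 % in dusk and 5.96 % in spring.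

    Z + Q ⇌ E + Q, rate k1*[Z]*[Q] forward; the back reaction follows from the equilibrium constant (K = 0.520, k = 9.37 M⁻¹ h⁻¹)
    L ⇌ E, rate k2*(cs2 - [E]) while solid is left; crystals form when [E] > cs2 (solubility = 0.270 M, k = 3.18 h⁻¹)
    E ⇌ X (K = 0.274, k = 0.121 h⁻¹)
    D ⇌ Z, rate k4*(cs4 - [Z]) while solid is left; crystals form when [Z] > cs4 (solubility = 0.780 M, k = 0.350 h⁻¹)
    X + Q ⇌ G + Q, rate k5*[Q]*[X] forward; the back reaction follows from the equilibrium constant (K = 2.00, k = 2.30 M⁻¹ h⁻¹)

- At 4.00 h dusk holds D at 0 % and spring at 73.6 %, where the common loss left spring 72.2 %. Dusk's E moves by 5 points when its charge of D reaches 0.842 M, of which the common loss leaves 17.5 %. The neighbouring spring flask with 0.062 M of Q, for which the common loss again gives 72.2 %, holds D at 72.4 %.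

The numbers in the tables stem from a simulated flask on assumed constants, noise included.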